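The synthesis rests on the bond between C5 of the dihydropyran, the β-carbon of its enol ether O1–C6=C5, and C1' of the cyclohexane. The key step exploits this enol ether: the 5-metallated dihydropyran (from iodide 13) acts as a masked α-acylvinyl anion, and C1' is offered as the carbonyl of ketone 5. Addition followed by mild acid joins the C8 and C7 halves and, in the same operation, transposes the enol ether into a ring-opened hydroxy enone with a tetrasubstituted C5=C1' alkene. Copper hydride then puts hydrogen on C1' anti to the axial C3' bromine, and cyclodehydration rebuilds the pyran. The halves come from a D-glutamic acid ester and (R)-limonene.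

Key step: step 8

Remark on the chemistry: primed locants denote the cyclohexane ring; 3, 4, 11, 16, 17 and 18 are carried on as isomer mixtures at centres (or at the C5=C1' geometry) that later steps erase, so their SMILES leave these elements open.

Step 1
Reactants: 1 (R)-(+)-limonene
Product: 2 (1S,2S,4R)-2-bromo-1-chloro-1-methyl-4-(prop-1-en-2-yl)cyclohexane
Conditions: Bu4NBrCl2 (1.0 equiv), CH2Cl2, −40 °C → 0 °C
Reagents that add atoms: tetrabutylammonium dichlorobromate (Bu4NCl·BrCl), CCCC[N+](CCCC)(CCCC)CCCC.[Cl-].ClBr
Why: Electrophilic anti-bromochlorination through a bromonium ion: the trisubstituted ring alkene is far more nucleophilic than the isopropenyl group, bromonium formation is reversible on both faces, and chloride should open at the tertiary carbon, in the trans-diaxial sense, only the bromonium that lies anti to the equatorial isopropenyl group, so that C4 of limonene sets C1 (S, Cl) and C2 (S, Br).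

Step 2
Reactants: 2 (1S,2S,4R)-2-bromo-1-chloro-1-methyl-4-(prop-1-en-2-yl)cyclohexane
Product: 5 (3S,4S)-3-bromo-4-chloro-4-methylcyclohexan-1-one, via methoxy hydroperoxide 3 (not isolated), via TEMPO alkoxyamine 4 (not isolated)
Conditions: O3, MeOH, −78 °C; then FeSO4·7H2O (1.2 equiv), TEMPO (1.5 equiv), −78 °C → rt; then magnesium bis(monoperoxyphthalate) hexahydrate (2.5 equiv), rt
Reagents that add atoms: TEMPO, CC1(C)CCCC(C)(C)N1[O]
Why: Oxodealkenylation (Criegee ozonolysis in methanol, reductive O–O cleavage by divalent iron, β-scission with loss of methyl acetate, trapping of the secondary radical by TEMPO, and peracid-induced fragmentation of the alkoxyamine) replaces the C(sp3)–C(sp2) bond by C=O; the carbon that loses its configuration becomes the carbonyl carbon, and the two halogen-bearing centres are not involved.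

Step 3
Reactants: 6 D-glutamic acid 5-methyl ester
Product: 7 (R)-2-bromo-5-methoxy-5-oxopentanoic acid
Conditions: NaNO2, aq. HBr (excess), −5 °C → 0 °C
Reagents that add atoms: hydrobromic acid, Br
Why: Diazotisation–bromide substitution of an α-amino acid should proceed with net retention (two successive inversions through participation of the neighbouring carboxylate) and so carries the (R) centre of the D-amino acid into the C–Br centre.

Step 4
Reactants: 7 (R)-2-bromo-5-methoxy-5-oxopentanoic acid
Product: 8 dimethyl (R)-2-bromopentanedioate
Conditions: MeOH, H2SO4 (cat.), rt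
Reagents that add atoms: methanol, CO
Why: Fischer esterification of the free acid, which leaves the α-bromo centre untouched under these mild acidic conditions.

Step 5
Reactants: 8 dimethyl (R)-2-bromopentanedioate
Product: 10 (R)-5-bromo-6,6-dimethyloxan-2-one, via bromohydrin ester 9 (not isolated)
Conditions: MeMgBr (2.1 equiv), THF, −78 °C → −40 °C; cold aq. NH4Cl; then p-TsOH·H2O (cat.), CH2Cl2, rt
Reagents that add atoms: methylmagnesium bromide, C[Mg]Br
Why: Double Grignard addition to the inductively activated α-bromo ester, which should react well before the remote ester at −78 °C, is followed by acid-catalysed lactonisation of the tertiary alcohol (six-membered ring, gem-dimethyl assistance); the cold quench keeps the bromohydrin alkoxide from closing to an epoxide, and the C–Br centre is not touched.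

Step 6
Reactants: 10 (R)-5-bromo-6,6-dimethyloxan-2-one
Product: 12 (R)-3-bromo-2,2,6-trimethyl-3,4-dihydro-2H-pyran, via methyl lactol 11 (not isolated)
Conditions: MeLi (1.05 equiv), THF, −78 °C; AcOH quench at −78 °C; then PPTS (cat.), 4 Å MS, benzene, reflux
Reagents that add atoms: methyllithium, C[Li]
Why: Addition of MeLi to a lactone stops at the tetrahedral lithium lactolate at −78 °C, and acid-catalysed dehydration of the resulting methyl lactol should give the more stable endocyclic enol ether (C5=C6) of the 6-methyl-3,4-dihydro-2H-pyran.

Step 7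
Reactants: 12 (R)-3-bromo-2,2,6-trimethyl-3,4-dihydro-2H-pyran
Product: 13 (R)-3-bromo-5-iodo-2,2,6-trimethyl-3,4-dihydro-2H-pyran
Conditions: NIS (1.1 equiv), AgNO3 (cat.), MeCN, rt → 60 °C
Reagents that add atoms: N-iodosuccinimide, O=C1CCC(=O)N1I
Why: Electrophilic iodination of an enol ether at its β-carbon (iodonium transfer to C5, C6 oxocarbenium ion, loss of the C5 proton), the reaction type by which glycals are converted into 2-iodoglycals, should give the tetrasubstituted vinyl iodide as the thermodynamic product.

Step 8
Reactants: 13 (R)-3-bromo-5-iodo-2,2,6-trimethyl-3,4-dihydro-2H-pyran; 5 (3S,4S)-3-bromo-4-chloro-4-methylcyclohexan-1-one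
Product: 17 (5R)-5-bromo-3-[(3S,4S)-3-bromo-4-chloro-4-methylcyclohexylidene]-6-hydroxy-6-methylheptan-2-one, via vinyllithium 14 (not isolated), via organocerium reagent 15 (not isolated), via tertiary carbinol 16 (not isolated)
Conditions: t-BuLi (2.0 equiv), Et2O, −78 °C; CeCl3 (anhydrous, THF slurry), −78 °C; then 5, THF, −78 °C; aq. NH4Cl; then 5% aq. oxalic acid, THF, 0 °C
Reagents that add atoms: water, O
Why: Iodine–lithium exchange at the sp2 carbon C5 is far faster than exchange at the secondary alkyl bromide at −78 °C, and the trivalent-cerium reagent 15, a strong nucleophile but a weak base, should add to the carbonyl of 5 faster than it enolises it, so the C5–C1' bond forms by 1,2-addition of a β-alkoxyvinyl organometallic to a ketone. In dilute acid the tertiary carbinol of 16, which is vinylogous to the ring oxygen O1, ionises to the 2-oxoniadiene, water adds at C6 and the hemiketal opens, so that the enol ether is transposed into the enone 17; this is the known use of β-alkoxyvinyl anions as α-acylvinyl anion equivalents. No ring is closed; the dihydropyran is opened here and closes again in step 9. No stereocenter is created, since C1' becomes sp2 and both geometrical isomers of 17 converge in step 9, and C3, C3' and C4' are not touched. The step needs exchange at C–I before C–Br (rate difference at −78 °C), carbonyl addition before loss of HBr from the β-bromo ketone (low basicity of the cerium reagent), and survival of the trans-β-alkoxyvinyl metal against ring-opening elimination (−78 °C throughout and immediate transmetallation).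

Step 9
Reactants: 17 (5R)-5-bromo-3-[(3S,4S)-3-bromo-4-chloro-4-methylcyclohexylidene]-6-hydroxy-6-methylheptan-2-one
Product: 19 laucapyranoid A, via saturated hydroxy ketone 18 (not isolated)
Conditions: [(Ph3P)CuH]6 (0.5 equiv), H2O (3 equiv), benzene, rt; filtration through SiO2; then PPTS (cat.), 4 Å MS, benzene, 60 °C
Reagents that add atoms: none
Why: In this copper hydride conjugate reduction the bulky monovalent-copper hydride should attack C1' of the alkylidenecyclohexane equatorially, on the face anti to the axial C3' bromine of the chair that carries both halogens axially, which sets C1' (S) with the side chain cis to bromine (a kinetic result, since the centre cannot epimerise afterwards), and acid-catalysed cyclodehydration of the δ-hydroxy ketone through its six-membered hemiketal then erases the C5 centre and should give the more substituted endocyclic enol ether.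

Compound list
1 | (R)-(+)-limonene, (4R)-1-methyl-4-(prop-1-en-2-yl)cyclohex-1-ene | CC1=CC[C@@H](CC1)C(C)=C | starting material
2 | (1S,2S,4R)-2-bromo-1-chloro-1-methyl-4-(prop-1-en-2-yl)cyclohexane | CC(=C)[C@@H]1CC[C@](C)(Cl)[C@@H](Br)C1 | intermediate
3 | 1-[(1R,3S,4S)-3-bromo-4-chloro-4-methylcyclohexyl]-1-methoxyethyl hydroperoxide (either configuration at the peroxy carbon) | COC(C)(OO)[C@@H]1CC[C@](C)(Cl)[C@@H](Br)C1 | intermediate
4 | 1-{[(3S,4S)-3-bromo-4-chloro-4-methylcyclohexyl]oxy}-2,2,6,6-tetramethylpiperidine (both C1 epimers) | CC1(C)CCCC(C)(C)N1OC2CC[C@](C)(Cl)[C@@H](Br)C2 | intermediate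
5 | (3S,4S)-3-bromo-4-chloro-4-methylcyclohexan-1-one | O=C1CC[C@](C)(Cl)[C@@H](Br)C1 | intermediate
6 | D-glutamic acid 5-methyl ester, (R)-2-amino-5-methoxy-5-oxopentanoic acid | COC(=O)CC[C@@H](N)C(=O)O | starting material
7 | (R)-2-bromo-5-methoxy-5-oxopentanoic acid | COC(=O)CC[C@@H](Br)C(=O)O | intermediate
8 | dimethyl (R)-2-bromopentanedioate | COC(=O)CC[C@@H](Br)C(=O)OC | intermediate
9 | methyl (R)-4-bromo-5-hydroxy-5-methylhexanoate | COC(=O)CC[C@@H](Br)C(C)(C)O | intermediate
10 | (R)-5-bromo-6,6-dimethyloxan-2-one | O=C1CC[C@@H](Br)C(C)(C)O1 | intermediate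
11 | (5R)-5-bromo-2,6,6-trimethyloxan-2-ol (both anomers, in equilibrium with the open hydroxy ketone) | CC1(O)CC[C@@H](Br)C(C)(C)O1 | intermediate
12 | (R)-3-bromo-2,2,6-trimethyl-3,4-dihydro-2H-pyran | CC1=CC[C@@H](Br)C(C)(C)O1 | intermediate
13 | (R)-3-bromo-5-iodo-2,2,6-trimethyl-3,4-dihydro-2H-pyran | CC1=C(I)C[C@@H](Br)C(C)(C)O1 | intermediate
14 | [(3R)-3-bromo-2,2,6-trimethyl-3,4-dihydro-2H-pyran-5-yl]lithium | CC1=C([Li])C[C@@H](Br)C(C)(C)O1 | intermediate
15 | [(3R)-3-bromo-2,2,6-trimethyl-3,4-dihydro-2H-pyran-5-yl]cerium dichloride | CC1=C([Ce](Cl)Cl)C[C@@H](Br)C(C)(C)O1 | intermediate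
16 | (3S,4S)-3-bromo-1-[(3R)-3-bromo-2,2,6-trimethyl-3,4-dihydro-2H-pyran-5-yl]-4-chloro-4-methylcyclohexan-1-ol (either C1 epimer) | CC1=C(C2(O)CC[C@](C)(Cl)[C@@H](Br)C2)C[C@@H](Br)C(C)(C)O1 | intermediate
17 | (5R)-5-bromo-3-[(3S,4S)-3-bromo-4-chloro-4-methylcyclohexylidene]-6-hydroxy-6-methylheptan-2-one (E/Z mixture) | CC(=O)C(=C1CC[C@](C)(Cl)[C@@H](Br)C1)C[C@@H](Br)C(C)(C)O | intermediate
18 | (5R)-5-bromo-3-[(1S,3S,4S)-3-bromo-4-chloro-4-methylcyclohexyl]-6-hydroxy-6-methylheptan-2-one (both C3 epimers) | CC(=O)C([C@H]1CC[C@](C)(Cl)[C@@H](Br)C1)C[C@@H](Br)C(C)(C)O | intermediate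
19 | laucapyranoid A, (3R)-3-bromo-5-[(1S,3S,4S)-3-bromo-4-chloro-4-methylcyclohexyl]-2,2,6-trimethyl-3,4-dihydro-2H-pyran | CC1=C([C@H]2CC[C@](C)(Cl)[C@@H](Br)C2)C[C@@H](Br)C(C)(C)O1 | target

Total step count: 9
Longest linear sequence: 7 steps (steps 3 to 9, from 6); steps 1 and 2 form the second branch.

Steps most likely to fail

Step 8. The trans-β-alkoxyvinyl metal may undergo ring-opening β-elimination (loss of the alkoxide, giving an alkyne) before it is transmetallated. The β-bromo ketone may be deprotonated and lose HBr instead of being attacked at carbon. On prolonged acid contact the new tetrasubstituted alkene may deconjugate into the ring. Fallback: the C5 nucleophile is changed from a vinyl metal to an enolate, setting out from lactone 10 and ketone 5. Lactone 10 is deprotonated (LiN(i-Pr)2, THF, −78 °C), and the enolate is transmetallated with CeCl3 and added to 5 to give the β-hydroxy lactone F1. Acetylation (Ac2O, DMAP) gives the tertiary acetate F2, and DBU removes acetic acid by the E1cB path to give the α-cyclohexylidene lactone F3. MeLi (one equivalent, −78 °C) followed by aqueous work-up opens the lactolate to the hydroxy enone, so the route is rejoined at 17.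

Step 9. Hydride transfer to the crowded, twisted tetrasubstituted enone may be too slow or may go to the carbonyl, and facial selectivity at C1' may erode. Fallback: hydrogen is delivered as H2 from a cationic iridium catalyst instead of as hydride. Compound 17 is hydrogenated with [Ir(cod)(PCy3)(py)]PF6 (H2, CH2Cl2), a catalyst class that accepts tetrasubstituted alkenes and any deconjugated isomer, with the metal approaching anti to the axial bromine. This gives 18, where the route is rejoined, and the PPTS cyclodehydration follows as before. No compound outside the list is made (F0).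

Step 5. The Grignard reagent may also add to the distal ester, may undergo bromine–magnesium exchange at the α-bromo ester, or the bromohydrin alkoxide may close to an epoxide. Fallback: the two carboxyl termini are told apart by oxidation level instead of by rate, setting out from acid 7. Coupling with N,O-dimethylhydroxylamine (EDC, N-methylmorpholine) gives the N-methoxy-N-methylamide F4. MeMgBr (one equivalent, −78 °C) gives the α-bromo methyl ketone F5. MeMgBr with CeCl3 at −78 °C, which should add to the ketone and spare the ester, gives the bromohydrin ester 9, where the route is rejoined before lactonisation.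

Further compounds
F1 | step 8 | (5R)-5-bromo-3-[(3S,4S)-3-bromo-4-chloro-1-hydroxy-4-methylcyclohexyl]-6,6-dimethyloxan-2-one | O=C1C(C[C@@H](Br)C(C)(C)O1)C2(O)CC[C@](C)(Cl)[C@@H](Br)C2
F2 | step 8 | (3S,4S)-3-bromo-1-[(5R)-5-bromo-6,6-dimethyl-2-oxooxan-3-yl]-4-chloro-4-methylcyclohexyl acetate | O=C1C(C[C@@H](Br)C(C)(C)O1)C2(OC(C)=O)CC[C@](C)(Cl)[C@@H](Br)C2
F3 | step 8 | (5R)-5-bromo-3-[(3S,4S)-3-bromo-4-chloro-4-methylcyclohexylidene]-6,6-dimethyloxan-2-one | O=C1C(C[C@@H](Br)C(C)(C)O1)=C2CC[C@](C)(Cl)[C@@H](Br)C2
F0 | step 9 | none | none
F4 | step 5 | methyl (R)-4-bromo-5-[methoxy(methyl)amino]-5-oxopentanoate | COC(=O)CC[C@@H](Br)C(=O)N(C)OC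
F5 | step 5 | methyl (R)-4-bromo-5-oxohexanoate | COC(=O)CC[C@@H](Br)C(C)=O
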